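## Retrosynthetic overview

1. The side chain is attached last: the C12–C13 bond comes from a B-alkyl Suzuki–Miyaura coupling of a C9-vinyl diol (vinyl group derived from a C11 acyl group) with the (E)-enol triflate of methyl acetoacetate.
2. The 6,8-diol and the trans ring fusion come from a 7-oxanorbornan-6-one: reductive cleavage of the C5–O bond (alpha to the C6 ketone) leaves the oxygen on C8, and the C6 ketone is then reduced to the equatorial alcohol.
3. Key disconnection: C8–C9 together with C5–C10, by a catalytic enantioselective intramolecular Diels–Alder reaction of a 3-silyloxyfuran (dearomatisation) with an (E)-enoyl imide. Rings A and B both close in this step (ring A through C5–C10, ring B through C8–C9), with a temporary C5–O–C8 bridge.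
4. The achiral precursor is made by C4–C5 bond formation: tert-alkylation of 3-silyloxy-5-methylfuran with the tertiary chloride obtained from the (2E)-geranic acid imide.
5. Enabling feature: the ring B segment C5–C6(O)–C7–C8(O)(C17), a ring-fusion carbon and a methyl carbinol carbon in 1,4-relationship with oxygen on C6, is the atom pattern of 5-methylfuran-3(2H)-one (ring oxygen = O8, ketone oxygen = O6, 5-methyl = C17). The geranoyl unit supplies C1–C4, C9–C11 and C18–C20.

Key step: step 6

Remarks:
- Labdane numbering is used for all bicyclic compounds: ring A = C1–C5 and C10; ring B = C5–C10; side chain C11–C16; C17 on C8; C18 and C19 on C4; C20 on C10.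
- (2E)-Geranic acid and 5-methylfuran-3(2H)-one are taken as commercially available. Any (2Z)-acid in technical geranic acid is to be removed at the first imide stage.
- (S,S)-t-Bu-box = 2,2'-(propane-2,2-diyl)bis[(4S)-4-tert-butyl-4,5-dihydro-1,3-oxazole].

## Route

Step 1
Reactants: 1 (2E)-geranic acid; 2 1,3-oxazolidin-2-one
Product: 4 3-[(2E)-3,7-dimethylocta-2,6-dienoyl]-1,3-oxazolidin-2-one, via geranic pivalic mixed anhydride 3 (not isolated)
Conditions: t-BuCOCl, Et3N, THF, −20 °C; then LiCl, 2, rt
Reagents that add atoms: none
Why: Mixed-anhydride N-acylation of an oxazolidinone installs the two-point-binding imide that will carry the chiral Lewis acid in step 6, without touching the (2E)-alkene and without forming a stereocentre.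

Step 2
Reactants: 4 geranoyl imide
Product: 5 3-[(2E)-7-chloro-3,7-dimethyloct-2-enoyl]-1,3-oxazolidin-2-one
Conditions: HCl (g), CH2Cl2, −20 → 0 °C
Reagents that add atoms: hydrogen chloride, Cl
Why: Markovnikov hydrochlorination should occur only at the electron-rich trisubstituted 6,7-alkene, since the acceptor-substituted 2,3-alkene is not protonated under these conditions.

Step 3
Reactants: 6 5-methylfuran-3(2H)-one
Product: 7 tert-butyldimethyl[(5-methylfuran-3-yl)oxy]silane
Conditions: TBSOTf, Et3N, CH2Cl2, 0 °C
Reagents that add atoms: tert-butyldimethylsilyl trifluoromethanesulfonate, CC(C)(C)[Si](C)(C)OS(=O)(=O)C(F)(F)F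
Why: Soft enolisation with O-silylation (silyl enol ether formation) is driven by aromatisation to the 3-silyloxyfuran.

Step 4
Reactants: 5 tertiary chloride; 7 silyloxyfuran
Product: 8 3-[(2E)-3,7-dimethyl-7-(5-methyl-3-oxo-2,3-dihydrofuran-2-yl)oct-2-enoyl]-1,3-oxazolidin-2-one (racemic at the furanone carbon)
Conditions: TiCl4 (2.2 equiv), CH2Cl2, −78 → −40 °C
Reagents that add atoms: none
Why: Lewis-acid-induced SN1 alpha-tert-alkylation of a silyl enol ether should trap the tertiary cation at the furan carbon that is both enol-ether beta-carbon and furan alpha-position, forming the C4–C5 bond; the new stereocentre is racemic and is erased in step 5.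

Step 5
Reactants: 8 furanone imide
Product: 9 3-[(2E)-7-{3-[(tert-butyldimethylsilyl)oxy]-5-methylfuran-2-yl}-3,7-dimethyloct-2-enoyl]-1,3-oxazolidin-2-one
Conditions: TBSOTf, Et3N, CH2Cl2, 0 °C
Reagents that add atoms: tert-butyldimethylsilyl trifluoromethanesulfonate, CC(C)(C)[Si](C)(C)OS(=O)(=O)C(F)(F)F
Why: Aromatising O-silylation of the furanone (silyl enol ether formation) gives the achiral, fully substituted electron-rich diene.

Step 6
Reactants: 9 silyloxyfuran imide
Product: 10 oxa-bridged cycloadduct (C5–O–C8 bridge anti to C20; C9 acyl group syn to C20; H9 syn to the bridge; C6=C7 silyl enol ether)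
Conditions: [Cu((S,S)-t-Bu-box)](SbF6)2 (10 mol %), 4 Å MS, CH2Cl2, −40 → 0 °C
Reagents that add atoms: none
Why: The cationic divalent copper complex binds the imide in two-point fashion (s-cis enoyl) and lowers the LUMO of the C9=C10 alkene, so that the silyloxyfuran should add across it in an asynchronous normal-demand intramolecular [4+2] cycloaddition in which the C5–C10 bond leads (vinylogous Mukaiyama–Michael character) and the C8–C9 bond completes the dearomatisation. The closest known reaction types are the copper–bis(oxazoline)-catalysed enantioselective Diels–Alder reaction of furan with N-enoyl oxazolidinones, its intramolecular variant with triene imides, and the Lewis-acid-promoted intramolecular Diels–Alder reaction of 2-alkylfurans with a four-atom tether. Ring A closes through C5–C10 as a six-membered carbocycle spanned by the C1–C4 tether (tether syn to the oxygen bridge), and ring B closes through C8–C9 as the six-membered ring of a 7-oxabicyclo[2.2.1]heptene whose C5–O–C8 bridge is temporary. C9 and C10 take their relative configuration from suprafacial addition to the (E)-alkene (C20 and C11 cis); C5 and C8 are tied to one face by the furan oxygen, so the later C8 hydroxyl is anti to C20 and C17 syn to it; the tether-exo, acyl-endo transition state places C20 and the C9 acyl group anti to the bridge; and the absolute sense comes from the tert-butyl groups of the ligand, which shield the si face of C9 in the square-planar complex so that the furan adds to the re face. The step needs facial selectivity, the tether-exo mode and survival of the bridged silyl enol ether: the gem-dimethyl group at C4 favours the reactive rotamer, the silyloxy group at C6 raises the HOMO with its largest coefficient at C5 (matched to the beta-carbon C10), the bidentate imide secures catalyst control, and the weakly Lewis acidic catalyst at low temperature should spare the bridge.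

Step 7
Reactants: 10 cycloadduct
Product: 12 bridged keto alcohol (C5–O–C8 bridge; C6 ketone; C11 primary alcohol), via enol-ether alcohol 11 (not isolated)
Conditions: LiBH4, MeOH (1 equiv), THF, 0 °C; then 0.5 M HCl, THF, 0 °C
Reagents that add atoms: none
Why: Reductive cleavage of the N-acyl oxazolidinone gives the primary alcohol, and acid hydrolysis of the silyl enol ether proceeds by C7 protonation (no enolate, hence no beta-elimination of the bridging oxygen) to the 7-oxanorbornan-2-one; no stereocentre is touched.

Step 8
Reactants: 12 bridged keto alcohol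
Product: 14 triol (trans-decalin; C6 hydroxyl equatorial and anti to C20; C8 hydroxyl anti to C20; C11 primary alcohol), via hydroxy ketone 13 (not isolated)
Conditions: Li (8 equiv), NH3/THF, −78 °C; then EtOH, −78 → −40 °C; NH4Cl
Reagents that add atoms: none
Why: Dissolving-metal reductive cleavage of the alpha-alkoxy ketone (known for 7-oxanorbornan-2-ones) breaks only the C5–O bond and gives the C5=C6 enolate; ethanol should then protonate C5 on the face opposite C20 (trans ring fusion), and the remaining lithium reduces the C6 ketone to the thermodynamically favoured equatorial alcohol, cis to the C8 hydroxyl.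

Step 9
Reactants: 14 triol
Product: 15 hydroxy aldehyde (C11 aldehyde; C6 and C8 hydroxyls free)
Conditions: TEMPO (10 mol %), PhI(OAc)2, CH2Cl2, rt
Reagents that add atoms: none
Why: Oxoammonium-mediated oxidation is chemoselective for the primary alcohol over the secondary and tertiary ones, and the trans relationship of C11 and O6 across ring B prevents lactol formation.

Step 10
Reactants: 15 hydroxy aldehyde
Product: 16 C9-vinyl diol (13,14,15,16-tetranorlabd-11-ene-6,8-diol of the ent series)
Conditions: Ph3PCH3Br, KOtBu, THF, 0 °C → rt
Reagents that add atoms: methyltriphenylphosphonium bromide, C[P+](c1ccccc1)(c1ccccc1)c1ccccc1.[Br-]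
Why: Wittig methylenation with the non-stabilised ylide should be faster than enolisation or retro-aldol cleavage of the beta-hydroxy aldehyde, so C9 keeps its configuration.

Step 11
Reactants: 17 methyl acetoacetate
Product: 18 methyl (2E)-3-{[(trifluoromethyl)sulfonyl]oxy}but-2-enoate
Conditions: Tf2O, aq. Me4NOH, hexane, 5 °C
Reagents that add atoms: trifluoromethanesulfonic anhydride, O=S(=O)(OS(=O)(=O)C(F)(F)F)C(F)(F)F
Why: O-Triflation of the non-chelated tetraalkylammonium enolate of the beta-keto ester should give the (E)-enol triflate, with the triflate trans to the ester.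

Step 12
Reactants: 16 C9-vinyl diol; 18 (E)-enol triflate
Product: 20 methyl (2E)-5-[(1S,2S,4R,4aR,8aR)-2,4-dihydroxy-2,5,5,8a-tetramethyldecahydronaphthalen-1-yl]-3-methylpent-2-enoate (target), via B-alkyl-9-BBN 19 (not isolated)
Conditions: 9-BBN (3 equiv), THF, rt; then 18, Pd(dppf)Cl2 (5 mol %), aq. K3PO4, DMF, rt → 50 °C
Reagents that add atoms: none
Why: Anti-Markovnikov hydroboration of the vinyl group followed by B-alkyl Suzuki–Miyaura coupling, which retains the geometry of the enol triflate, forms the C12–C13 bond and should give the (13E)-enoate without touching any stereocentre.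

## Compound list

1 | (2E)-geranic acid, (2E)-3,7-dimethylocta-2,6-dienoic acid | CC(C)=CCC/C(C)=C/C(=O)O | starting material
2 | 1,3-oxazolidin-2-one | O=C1NCCO1 | starting material
3 | geranic pivalic mixed anhydride | CC(C)=CCC/C(C)=C/C(=O)OC(=O)C(C)(C)C | intermediate
4 | 3-[(2E)-3,7-dimethylocta-2,6-dienoyl]-1,3-oxazolidin-2-one | CC(C)=CCC/C(C)=C/C(=O)N1CCOC1=O | intermediate
5 | 3-[(2E)-7-chloro-3,7-dimethyloct-2-enoyl]-1,3-oxazolidin-2-one | CC(C)(Cl)CCC/C(C)=C/C(=O)N1CCOC1=O | intermediate
6 | 5-methylfuran-3(2H)-one | CC1=CC(=O)CO1 | starting material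
7 | tert-butyldimethyl[(5-methylfuran-3-yl)oxy]silane | Cc1cc(O[Si](C)(C)C(C)(C)C)co1 | intermediate
8 | 3-[(2E)-3,7-dimethyl-7-(5-methyl-3-oxo-2,3-dihydrofuran-2-yl)oct-2-enoyl]-1,3-oxazolidin-2-one, racemic at the furanone carbon | CC1=CC(=O)C(O1)C(C)(C)CCC/C(C)=C/C(=O)N2CCOC2=O | intermediate
9 | 3-[(2E)-7-{3-[(tert-butyldimethylsilyl)oxy]-5-methylfuran-2-yl}-3,7-dimethyloct-2-enoyl]-1,3-oxazolidin-2-one | Cc1cc(O[Si](C)(C)C(C)(C)C)c(o1)C(C)(C)CCC/C(C)=C/C(=O)N2CCOC2=O | intermediate
10 | oxa-bridged cycloadduct: C5–O–C8 bridge anti to C20, H9 syn to the bridge, C9 acyl (oxazolidinone imide) syn to C20, C6=C7 TBS enol ether | O=C(N1CCOC1=O)[C@H]2[C@]3(C)CCCC(C)(C)[C@]34O[C@@]2(C)C=C4O[Si](C)(C)C(C)(C)C | intermediate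
11 | enol-ether alcohol: as 10 with C11 as CH2OH | OC[C@H]1[C@]2(C)CCCC(C)(C)[C@]23O[C@@]1(C)C=C3O[Si](C)(C)C(C)(C)C | intermediate
12 | bridged keto alcohol: C5–O–C8 bridge, C6 ketone, C11 CH2OH | OC[C@H]1[C@]2(C)CCCC(C)(C)[C@]23O[C@@]1(C)CC3=O | intermediate
13 | hydroxy ketone: trans-decalin, C6 ketone, C8 hydroxyl anti to C20, C11 CH2OH | OC[C@H]1[C@]2(C)CCCC(C)(C)[C@H]2C(=O)C[C@]1(C)O | intermediate
14 | triol: trans-decalin, C6 and C8 hydroxyls both anti to C20, C11 CH2OH syn to C20 | OC[C@H]1[C@]2(C)CCCC(C)(C)[C@H]2[C@H](O)C[C@]1(C)O | intermediate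
15 | hydroxy aldehyde: as 14 with C11 as CHO | O=C[C@H]1[C@]2(C)CCCC(C)(C)[C@H]2[C@H](O)C[C@]1(C)O | intermediate
16 | C9-vinyl diol: as 14 with C9 bearing CH=CH2 | C=C[C@H]1[C@]2(C)CCCC(C)(C)[C@H]2[C@H](O)C[C@]1(C)O | intermediate
17 | methyl acetoacetate | COC(=O)CC(C)=O | starting material
18 | methyl (2E)-3-{[(trifluoromethyl)sulfonyl]oxy}but-2-enoate | COC(=O)/C=C(\C)OS(=O)(=O)C(F)(F)F | intermediate
19 | B-alkyl-9-BBN: boron on C12 of the hydroborated vinyl group of 16 (hydroxyls possibly borylated in the flask) | B3(C4CCCC3CCC4)CC[C@H]1[C@]2(C)CCCC(C)(C)[C@H]2[C@H](O)C[C@]1(C)O | intermediate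
20 | methyl (2E)-5-[(1S,2S,4R,4aR,8aR)-2,4-dihydroxy-2,5,5,8a-tetramethyldecahydronaphthalen-1-yl]-3-methylpent-2-enoate | COC(=O)/C=C(\C)CC[C@H]1[C@]2(C)CCCC(C)(C)[C@H]2[C@H](O)C[C@]1(C)O | target

## Step count

Total steps: 12. Longest linear sequence: 10 (steps 1, 2, 4, 5, 6, 7, 8, 9, 10, 12, from geranic acid); steps 3 and 11 prepare the two side components.

## Steps most likely to fail, with fallbacks

**Step 6 (key cycloaddition).**
- What may go wrong: the hindered beta,beta-disubstituted imide may be activated too weakly by the mild copper catalyst, giving no cycloaddition or a slow uncatalysed background reaction with poor facial selectivity. The Lewis acid may also ionise the bridging C8–O bond of the silyl enol ether.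
- Fallback (auxiliary control, a stronger chelating Lewis acid, and diastereomers that can be separated), setting out from acid 1 and returning at keto alcohol 12. Acid 1 is coupled with (4R)-4-benzyl-1,3-oxazolidin-2-one under the conditions of step 1 to give (4R)-4-benzyl-3-[(2E)-3,7-dimethylocta-2,6-dienoyl]-1,3-oxazolidin-2-one F1. HCl addition gives the tertiary chloride F2. TiCl4-mediated tert-alkylation of silyloxyfuran 7 gives the furanone imide F3. TBSOTf/Et3N gives the silyloxyfuran imide F4. Me2AlCl (1.4 equiv, CH2Cl2, −78 °C) forms the chelated s-cis imide, in which the benzyl group blocks the si face of C9, and the cycloadduct F5 is freed from the minor diastereomer by chromatography. LiBH4 followed by dilute HCl, as in step 7, releases the auxiliary and the silanol and gives keto alcohol 12.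

**Step 8 (one-pot bridge opening and ketone reduction).**
- What may go wrong: poor facial selectivity in the C6 reduction (axial alcohol); or retro-aldol opening of ring B in the transient beta-alkoxide ketone under the basic medium, followed by re-closure to the isomeric aldol.
- Fallback (the two events are separated and the hydride face is put under enzyme control), setting out from keto alcohol 12 and returning at triol 14. The bridge is opened under neutral conditions with SmI2 (THF/MeOH, −78 °C), the known reductive oxa-ring opening of 7-oxanorbornan-2-ones, and hydroxy ketone 13 is isolated. It is then reduced with an NADPH-dependent ketoreductase selected from a screening panel for delivery of hydride to the hindered face (isopropanol-coupled cofactor recycling, pH 7 buffer, 30 °C), which gives triol 14.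

**Step 10 (methylenation of the beta-hydroxy aldehyde).**
- What may go wrong: alkoxide-triggered retro-aldol cleavage of the C8–C9 bond, or epimerisation at C9, may compete with slow ylide addition to the hindered aldehyde.
- Fallback (side chain built through a methyl ketone under neutral olefination conditions), setting out from aldehyde 15 and returning at target 20. Aldehyde 15 is heated with 1-(triphenylphosphoranylidene)propan-2-one (toluene, 90 °C) to give the (11E)-enone F6. Hydrogenation (H2, Pd/C, EtOAc) gives the saturated 8-hydroxy-13-ketone F7. Horner–Wadsworth–Emmons olefination with trimethyl phosphonoacetate (NaH, THF) gives target 20, and the (13Z)-isomer is to be removed by chromatography.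

Further compounds
F1 | step 6 | (4R)-4-benzyl-3-[(2E)-3,7-dimethylocta-2,6-dienoyl]-1,3-oxazolidin-2-one | CC(C)=CCC/C(C)=C/C(=O)N1[C@H](Cc2ccccc2)COC1=O
F2 | step 6 | (4R)-4-benzyl-3-[(2E)-7-chloro-3,7-dimethyloct-2-enoyl]-1,3-oxazolidin-2-one | CC(C)(Cl)CCC/C(C)=C/C(=O)N1[C@H](Cc2ccccc2)COC1=O
F3 | step 6 | (4R)-4-benzyl-3-[(2E)-3,7-dimethyl-7-(5-methyl-3-oxo-2,3-dihydrofuran-2-yl)oct-2-enoyl]-1,3-oxazolidin-2-one | CC1=CC(=O)C(O1)C(C)(C)CCC/C(C)=C/C(=O)N2[C@H](Cc3ccccc3)COC2=O
F4 | step 6 | (4R)-4-benzyl-3-[(2E)-7-{3-[(tert-butyldimethylsilyl)oxy]-5-methylfuran-2-yl}-3,7-dimethyloct-2-enoyl]-1,3-oxazolidin-2-one | Cc1cc(O[Si](C)(C)C(C)(C)C)c(o1)C(C)(C)CCC/C(C)=C/C(=O)N2[C@H](Cc3ccccc3)COC2=O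
F5 | step 6 | oxa-bridged cycloadduct carrying the (4R)-4-benzyl-oxazolidinone auxiliary (ring stereochemistry as in 10) | O=C(N1[C@H](Cc2ccccc2)COC1=O)[C@H]3[C@]4(C)CCCC(C)(C)[C@]45O[C@@]3(C)C=C5O[Si](C)(C)C(C)(C)C
F0 | step 8 | none | none
F6 | step 10 | (11E)-enone: 6,8-dihydroxy-14,15-dinorlabd-11-en-13-one (ring stereochemistry as in 14) | CC(=O)/C=C/[C@H]1[C@]2(C)CCCC(C)(C)[C@H]2[C@H](O)C[C@]1(C)O
F7 | step 10 | 6,8-dihydroxy-14,15-dinorlabdan-13-one (ring stereochemistry as in 14) | CC(=O)CC[C@H]1[C@]2(C)CCCC(C)(C)[C@H]2[C@H](O)C[C@]1(C)O
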